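The route cuts the C1–C2 bond of ring B and treats it as a deleted nitrogen. The aryltetralin is made from a 1-aryl-3,4-dimethyl-2-benzazepine by extrusion of the ring nitrogen as N2. C1 is bonded to both ring A (at C8a) and ring C. Its C–N bond is therefore weak, and the radical left behind is a stabilised diarylmethyl radical; this is the feature exploited. In one operation the seven-membered ring contracts to ring B, C1–C2 forms, and C1 and C2 become stereocentres. The precursor 16 is a single (1S,3S,4R) isomer with ring A as benzyl ether and ring C as silyl ether. It is configured so that retention or relaxation gives the same all-trans product.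

Key step: step 10

Numbering used: in the tetralin, C1 carries ring C, C2 and C3 carry the methyl groups, C4 is the CH2, and C4a/C8a are the fusion carbons. Ring A is the fused arene, ring B the saturated ring, ring C the pendant aryl group and ring D the side-chain aryl group. Cα is the carbinol carbon and Cβ the ether carbon of the side chain.

Assumption: cyclic isodiazenes are taken to lose N2 mainly with retention at both carbon atoms, so the benzazepine is made as one defined isomer and not as an epimer mixture.

Step 1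
Reactants: 1 4-(benzyloxy)-3-methoxybenzyl alcohol
Product: 2 4-(benzyloxy)-3-methoxybenzyl bromide
Conditions: PBr3 (0.4 equiv), Et2O, 0 °C; used without storage
Reagents that add atoms: phosphorus tribromide, BrP(Br)Br
Why: Bromination of a primary benzylic alcohol with PBr3 (SN2 on the phosphite ester) is routine for alkoxybenzyl alcohols and leaves the aryl benzyl ether alone.

Step 2
Reactants: 2 4-(benzyloxy)-3-methoxybenzyl bromide; 3 (S)-4-benzyl-3-propionyloxazolidin-2-one
Product: 5 (S)-4-benzyl-3-[(R)-3-(4-benzyloxy-3-methoxyphenyl)-2-methylpropanoyl]oxazolidin-2-one, via sodium Z-enolate 4 (not isolated)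
Conditions: NaN(SiMe3)2, THF, −78 °C; then 2, −78 → −20 °C
Reagents that add atoms: none
Why: Evans asymmetric alkylation, in which the benzyl group of the (S)-auxiliary shields one face of the chelated Z-enolate 4, so the reactive benzylic bromide enters from the other face and sets the (R) centre that becomes C3.

Step 3
Reactants: 5 alkylated imide
Product: 6 (R)-3-[4-(benzyloxy)-3-methoxyphenyl]-2-methylpropan-1-ol
Conditions: NaBH4, THF/H2O, 0 °C → rt
Reagents that add atoms: none
Why: Hydride reduction of the exocyclic imide carbonyl releases the auxiliary and gives the primary alcohol without enolisation of the α-centre.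

Step 4
Reactants: 6 (R)-alcohol
Product: 7 (R)-3-[4-(benzyloxy)-3-methoxyphenyl]-2-methylpropanal
Conditions: TEMPO (cat.), PhI(OAc)2, CH2Cl2, rt; used directly
Reagents that add atoms: none
Why: The TEMPO/PhI(OAc)2 oxidation stops at the aldehyde under base-free conditions, which protects the α-methyl centre from epimerisation.

Step 5
Reactants: 7 (R)-aldehyde; 8 (R)-2-methylpropane-2-sulfinamide
Product: 9 (R)-N-{(1E,2R)-3-[4-(benzyloxy)-3-methoxyphenyl]-2-methylpropylidene}-2-methylpropane-2-sulfinamide
Conditions: CuSO4 (anhydrous), CH2Cl2, rt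
Reagents that add atoms: none
Why: Ellman condensation over a mild Lewis acidic desiccant gives the E-sulfinimine, avoids the enolisable ketimine of a ketone reductive amination and so keeps the only carbon stereocentre intact.

Step 6
Reactants: 9 sulfinimine
Product: 10 (R)-N-{(2S,3R)-4-[4-(benzyloxy)-3-methoxyphenyl]-3-methylbutan-2-yl}-2-methylpropane-2-sulfinamide
Conditions: MeMgBr, CH2Cl2, −48 °C; aq NH4Cl
Reagents that add atoms: methylmagnesium bromide, C[Mg]Br
Why: Ellman Grignard addition in a non-coordinating solvent runs through a six-membered chair with magnesium on the sulfinyl oxygen, so the (R)-sulfinyl group delivers methyl to the face that gives the (S) amine carbon (later C2) under reagent control.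

Step 7
Reactants: 10 sulfinamide
Product: 11 (2S,3R)-4-[4-(benzyloxy)-3-methoxyphenyl]-3-methylbutan-2-amine
Conditions: HCl (4 M in dioxane), MeOH, 0 °C → rt; aq NaOH work-up
Reagents that add atoms: none
Why: Acid methanolysis of the N–S bond is the standard removal of the sulfinyl group and touches neither the benzyl ether nor the two carbon centres.

Step 8
Reactants: 12 vanillin
Product: 13 3-methoxy-4-(triisopropylsilyloxy)benzaldehyde
Conditions: i-Pr3SiCl, imidazole, DMF, rt
Reagents that add atoms: triisopropylsilyl chloride, CC(C)[Si](Cl)(C(C)C)C(C)C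
Why: Phenol silylation gives a bulky aryl silyl ether that tolerates trifluoroacetic acid at moderate temperature and is orthogonal to the ring A benzyl ether.

Step 9
Reactants: 11 amine; 13 silylated vanillin
Product: 16 (1S,3S,4R)-8-(benzyloxy)-7-methoxy-1-[3-methoxy-4-(triisopropylsilyloxy)phenyl]-3,4-dimethyl-2,3,4,5-tetrahydro-1H-2-benzazepine, via E-imine 14 (not isolated), via 1,3-cis epimer 15 (not isolated)
Conditions: 4 Å molecular sieves, CH2Cl2, rt; then CF3CO2H (10 equiv), 0 → 40 °C until the epimer composition is constant; aq NaHCO3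
Reagents that add atoms: none
Why: Pictet–Spengler reaction (7-endo-trig attack of the ring A carbon para to the methoxy group on protonated 14, helped by the two backbone methyl groups); kinetic closure should give the 1,3-cis epimer 15, but the doubly benzylic, doubly para-oxygenated C1–N bond ionises reversibly in the acid, so C1 equilibrates and the 1,3-trans isomer 16, whose axial ring C escapes the in-plane contact with the peri hydrogen H9, is separated from residual 15 by chromatography.

Step 10
Reactants: 16 benzazepine; 17 N-(benzyloxy)-N-(pivaloyloxy)-4-(trifluoromethyl)benzamide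
Product: 20 (1S,2S,3R)-7-(benzyloxy)-6-methoxy-1-[3-methoxy-4-(triisopropylsilyloxy)phenyl]-2,3-dimethyl-1,2,3,4-tetrahydronaphthalene, via N-benzyloxy hydrazide 18 (not isolated), via isodiazene 19 (not isolated)
Conditions: 17 (1.5 equiv), THF (0.02 M), 45 °C, argon
Reagents that add atoms: none
Why: Proposed new method: the ring NH of 16 displaces pivalate at the amide nitrogen of 17, hydrazide 18 then shifts its benzyloxy group to the acyl carbon and releases isodiazene 19, and 19 expels N2, the weak doubly benzylic C1–N bond breaking first, to leave a diarylmethyl radical at C1 and a secondary alkyl radical at C2 joined through C8a, C4a, C4 and C3. The closest known reaction type is nitrogen deletion of benzylic secondary amines with anomeric amides, backed by the classical oxidation of N-amino-2-arylazacycles to ring-contracted carbocycles, but a ring nitrogen flanked by a diarylmethyl carbon and a branched non-benzylic carbon has not been shown. Ring B closes by radical–radical recombination of the singlet 1,6-diradical, a six-membered closure that makes C1–C2. C1 and C2 are first controlled by the configuration built into 16: both carbons are set free close together on the face that nitrogen leaves, so a least-motion collapse puts the new bond where each C–N bond stood (retention, 1,3-trans amine to 1,2-trans tetralin). Should the diradical live long enough to turn about C2–C3 or C1–C8a, the C3 methyl group takes control through a chair-like closure with ring C and both methyl groups equatorial, which is the same all-trans isomer. The selectivity needed is recombination over hydrogen transfer from C3–H or the C2 methyl group to C1, and the substrate secures it only through the short tether, the proximity of the two centres at birth and the masking of both phenols, while high dilution holds back isodiazene dimerisation.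

Step 11
Reactants: 20 silylated tetralin
Product: 21 4-[(1S,2S,3R)-7-(benzyloxy)-6-methoxy-2,3-dimethyl-1,2,3,4-tetrahydronaphthalen-1-yl]-2-methoxyphenol
Conditions: Bu4NF, AcOH (1.1 equiv each), THF, 0 °C
Reagents that add atoms: none
Why: Buffered fluoride cleavage of an aryl silyl ether frees only the ring C phenol, because the benzyl ether is inert to fluoride.

Step 12
Reactants: 21 ring C phenol; 22 ethyl (S)-lactate
Product: 23 ethyl (R)-2-{4-[(1S,2S,3R)-7-(benzyloxy)-6-methoxy-2,3-dimethyl-1,2,3,4-tetrahydronaphthalen-1-yl]-2-methoxyphenoxy}propanoate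
Conditions: PPh3, DIAD, THF, 0 °C → rt
Reagents that add atoms: none
Why: Mitsunobu etherification, in which the phenoxide displaces the activated lactate oxygen by SN2 with inversion, turns the (S) carbinol carbon into the (R) centre Cβ.

Step 13
Reactants: 23 ester
Product: 24 (R)-2-{4-[(1S,2S,3R)-7-(benzyloxy)-6-methoxy-2,3-dimethyl-1,2,3,4-tetrahydronaphthalen-1-yl]-2-methoxyphenoxy}propanal
Conditions: i-Bu2AlH (1.1 equiv), toluene, −78 °C; aq potassium sodium tartrate; used directly
Reagents that add atoms: none
Why: Partial ester reduction works because the aluminium hemiacetal persists at −78 °C until the quench, and immediate use of the α-aryloxy aldehyde guards Cβ against epimerisation.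

Step 14
Reactants: 25 4-bromo-2-methoxyphenol
Product: 26 1-(benzyloxy)-4-bromo-2-methoxybenzene
Conditions: BnBr, K2CO3, DMF, rt
Reagents that add atoms: benzyl bromide, BrCc1ccccc1
Why: Williamson etherification masks the ring D phenol with the same group as ring A, so both fall in one final operation.

Step 15
Reactants: 26 aryl bromide; 24 aldehyde
Product: 28 (1S,2R)-1-[4-(benzyloxy)-3-methoxyphenyl]-2-{4-[(1S,2S,3R)-7-(benzyloxy)-6-methoxy-2,3-dimethyl-1,2,3,4-tetrahydronaphthalen-1-yl]-2-methoxyphenoxy}propan-1-ol, via arylmagnesium bromide 27 (not isolated)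
Conditions: 26, Mg, THF, reflux; then 24, THF, −78 °C; aq NH4Cl
Reagents that add atoms: none
Why: Grignard addition under polar Felkin–Anh control, since in THF at low temperature the weakly basic aryloxy oxygen does not hold magnesium, the Cβ–O bond stands anti to the incoming aryl group and attack past the hydrogen gives the erythro (αS,βR) alcohol.

Step 16
Reactants: 28 dibenzyl ether
Product: 29 (1S,2R)-1-(4-hydroxy-3-methoxyphenyl)-2-{4-[(1S,2S,3R)-7-hydroxy-6-methoxy-2,3-dimethyl-1,2,3,4-tetrahydronaphthalen-1-yl]-2-methoxyphenoxy}propan-1-ol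
Conditions: H2 (1 atm), Pd/C, EtOAc, rt, stopped at two equivalents of H2
Reagents that add atoms: none
Why: Catalytic hydrogenolysis under neutral conditions cleaves both aryl benzyl ethers faster than the secondary benzylic alcohol and changes no stereocentre.

Compound list
1 | 4-(benzyloxy)-3-methoxybenzyl alcohol | COc1cc(CO)ccc1OCc1ccccc1 | starting material
2 | 4-(benzyloxy)-3-methoxybenzyl bromide | COc1cc(CBr)ccc1OCc1ccccc1 | intermediate
3 | (S)-4-benzyl-3-propionyloxazolidin-2-one | CCC(=O)N1[C@@H](Cc2ccccc2)COC1=O | starting material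
4 | sodium Z-enolate of 3 | C/C=C(\[O-])N1[C@@H](Cc2ccccc2)COC1=O.[Na+] | intermediate
5 | (S)-4-benzyl-3-[(R)-3-(4-benzyloxy-3-methoxyphenyl)-2-methylpropanoyl]oxazolidin-2-one | COc1cc(C[C@@H](C)C(=O)N2[C@@H](Cc3ccccc3)COC2=O)ccc1OCc1ccccc1 | intermediate
6 | (R)-3-[4-(benzyloxy)-3-methoxyphenyl]-2-methylpropan-1-ol | COc1cc(C[C@@H](C)CO)ccc1OCc1ccccc1 | intermediate
7 | (R)-3-[4-(benzyloxy)-3-methoxyphenyl]-2-methylpropanal | COc1cc(C[C@@H](C)C=O)ccc1OCc1ccccc1 | intermediate
8 | (R)-2-methylpropane-2-sulfinamide | CC(C)(C)[S@@](=O)N | starting material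
9 | (R)-sulfinyl E-aldimine of 7 | COc1cc(C[C@@H](C)/C=N/[S@](=O)C(C)(C)C)ccc1OCc1ccccc1 | intermediate
10 | (R)-N-{(2S,3R)-4-[4-(benzyloxy)-3-methoxyphenyl]-3-methylbutan-2-yl}-2-methylpropane-2-sulfinamide | COc1cc(C[C@@H](C)[C@H](C)N[S@](=O)C(C)(C)C)ccc1OCc1ccccc1 | intermediate
11 | (2S,3R)-4-[4-(benzyloxy)-3-methoxyphenyl]-3-methylbutan-2-amine | COc1cc(C[C@@H](C)[C@H](C)N)ccc1OCc1ccccc1 | intermediate
12 | vanillin | COc1cc(C=O)ccc1O | starting material
13 | 3-methoxy-4-(triisopropylsilyloxy)benzaldehyde | COc1cc(C=O)ccc1O[Si](C(C)C)(C(C)C)C(C)C | intermediate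
14 | E-imine of 11 and 13 | COc1cc(C[C@@H](C)[C@H](C)/N=C/c2ccc(O[Si](C(C)C)(C(C)C)C(C)C)c(OC)c2)ccc1OCc1ccccc1 | intermediate
15 | (1R,3S,4R) 1,3-cis epimer of 16 | CC(C)[Si](C(C)C)(C(C)C)Oc2ccc([C@@H]3c4cc(OCc5ccccc5)c(OC)cc4C[C@@H](C)[C@H](C)N3)cc2OC | intermediate
16 | (1S,3S,4R)-8-(benzyloxy)-7-methoxy-1-[3-methoxy-4-(triisopropylsilyloxy)phenyl]-3,4-dimethyl-2,3,4,5-tetrahydro-1H-2-benzazepine | CC(C)[Si](C(C)C)(C(C)C)Oc2ccc([C@H]3c4cc(OCc5ccccc5)c(OC)cc4C[C@@H](C)[C@H](C)N3)cc2OC | intermediate
17 | N-(benzyloxy)-N-(pivaloyloxy)-4-(trifluoromethyl)benzamide | CC(C)(C)C(=O)ON(OCc1ccccc1)C(=O)c1ccc(cc1)C(F)(F)F | starting material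
18 | N-(benzyloxy)-N-(benzazepin-2-yl)-4-(trifluoromethyl)benzamide derived from 16 | CC(C)[Si](C(C)C)(C(C)C)Oc2ccc([C@H]3c4cc(OCc5ccccc5)c(OC)cc4C[C@@H](C)[C@H](C)N3N(OCc6ccccc6)C(=O)c7ccc(cc7)C(F)(F)F)cc2OC | intermediate
19 | isodiazene (1,1-diazene) of 16 | CC(C)[Si](C(C)C)(C(C)C)Oc2ccc([C@H]3c4cc(OCc5ccccc5)c(OC)cc4C[C@@H](C)[C@H](C)[N+]3=[N-])cc2OC | intermediate
20 | (1S,2S,3R)-7-(benzyloxy)-6-methoxy-1-[3-methoxy-4-(triisopropylsilyloxy)phenyl]-2,3-dimethyl-1,2,3,4-tetrahydronaphthalene | CC(C)[Si](C(C)C)(C(C)C)Oc2ccc([C@H]3c4cc(OCc5ccccc5)c(OC)cc4C[C@@H](C)[C@@H]3C)cc2OC | intermediate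
21 | 4-[(1S,2S,3R)-7-(benzyloxy)-6-methoxy-2,3-dimethyl-1,2,3,4-tetrahydronaphthalen-1-yl]-2-methoxyphenol | Oc2ccc([C@H]3c4cc(OCc5ccccc5)c(OC)cc4C[C@@H](C)[C@@H]3C)cc2OC | intermediate
22 | ethyl (S)-lactate | CCOC(=O)[C@H](C)O | starting material
23 | ethyl (R)-2-aryloxypropanoate of 21 | CCOC(=O)[C@@H](C)Oc2ccc([C@H]3c4cc(OCc5ccccc5)c(OC)cc4C[C@@H](C)[C@@H]3C)cc2OC | intermediate
24 | (R)-2-aryloxypropanal of 21 | O=C[C@@H](C)Oc2ccc([C@H]3c4cc(OCc5ccccc5)c(OC)cc4C[C@@H](C)[C@@H]3C)cc2OC | intermediate
25 | 4-bromo-2-methoxyphenol | COc1cc(Br)ccc1O | starting material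
26 | 1-(benzyloxy)-4-bromo-2-methoxybenzene | COc1cc(Br)ccc1OCc1ccccc1 | intermediate
27 | [4-(benzyloxy)-3-methoxyphenyl]magnesium bromide | COc1cc([Mg]Br)ccc1OCc1ccccc1 | intermediate
28 | erythro (αS,βR) alcohol with both phenols benzylated | COc1cc([C@H](O)[C@@H](C)Oc2ccc([C@H]3c4cc(OCc5ccccc5)c(OC)cc4C[C@@H](C)[C@@H]3C)cc2OC)ccc1OCc1ccccc1 | intermediate
29 | CID53359464 | COc1cc([C@H](O)[C@@H](C)Oc2ccc([C@H]3c4cc(O)c(OC)cc4C[C@@H](C)[C@@H]3C)cc2OC)ccc1O | target

Total step count: 16. Longest linear sequence: 14 (steps 1–7, 9–13, 15, 16).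

Steps most likely to fail

**Step 10.**
- What may go wrong:
  - The nitrogen sits between two branched carbons, so N–N bond formation may be slow.
  - Hydrogen transfer inside the diradical may outrun C–C closure.
  - Stereochemical memory may be partly lost, with closure on the wrong face.
- The fallback gives up the radical closure and makes ring B by a cationic C1–C8a closure with known chemistry. It sets out from aldehyde 7 and comes back at tetralin 20.
- Seyferth–Gilbert homologation of 7 with the Ohira–Bestmann reagent (K2CO3, MeOH) should give 1-(benzyloxy)-2-methoxy-4-[(2R)-2-methylbut-3-yn-1-yl]benzene F1.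
- Phenol 25 is silylated (i-Pr3SiCl, imidazole) to (4-bromo-2-methoxyphenoxy)triisopropylsilane F2.
- Negishi carboalumination of F1 (AlMe3, Cp2ZrCl2 cat.), transmetalation with ZnCl2 and Pd(PPh3)4-catalysed coupling with F2 should give {4-[(1E,3R)-4-(4-benzyloxy-3-methoxyphenyl)-2,3-dimethylbut-1-en-1-yl]-2-methoxyphenoxy}triisopropylsilane F3.
- CF3CO2H in CH2Cl2 at 0 °C protonates the electron-rich styrene reversibly at C2. The para-oxygenated benzylic cation at C1 is then trapped by ring A, para to its methoxy group, in an intramolecular Friedel–Crafts alkylation. The chair-like transition state with all three substituents equatorial selects the all-trans compound 20.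

**Step 9.**
- What may go wrong:
  - Seven-membered closure of a donor-stabilised iminium ion may be slow.
  - The silyl ether may be lost if the acid has to be forced.
  - The share of the 1,3-trans epimer at equilibrium may be low. Residual 15 can be put back into the acid.
- The fallback replaces the iminium closure by a Bischler–Napieralski sequence. It sets out from 13 and 11 and comes back at 16.
- Pinnick oxidation of 13 (NaClO2, NaH2PO4, 2-methyl-2-butene) gives 3-methoxy-4-(triisopropylsilyloxy)benzoic acid F4.
- Carbodiimide coupling of F4 with 11 (EDC, HOBt) gives N-{(2S,3R)-4-[4-(benzyloxy)-3-methoxyphenyl]-3-methylbutan-2-yl}-3-methoxy-4-(triisopropylsilyloxy)benzamide F5.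
- Cyclodehydration of F5 (Tf2O, 2-chloropyridine, CH2Cl2, −78 → 40 °C) gives (3S,4R)-8-(benzyloxy)-7-methoxy-1-[3-methoxy-4-(triisopropylsilyloxy)phenyl]-3,4-dimethyl-4,5-dihydro-3H-2-benzazepine F6.
- NaBH4 in MeOH reduces F6 to the C1 epimers. These enter the same acid equilibration and separation to give 16.

**Step 15.**
- What may go wrong:
  - Magnesium chelation by the aryloxy and neighbouring methoxy oxygens may erode the facial selectivity.
  - The basic reagent may epimerise the α-aryloxy aldehyde.
- The fallback sets Cα by hydride delivery to a ketone instead of aryl delivery to an aldehyde. It sets out from 28 (as its Cα epimer mixture) and comes back at 28.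
- Dess–Martin oxidation gives (R)-1-[4-(benzyloxy)-3-methoxyphenyl]-2-{4-[(1S,2S,3R)-7-(benzyloxy)-6-methoxy-2,3-dimethyl-1,2,3,4-tetrahydronaphthalen-1-yl]-2-methoxyphenoxy}propan-1-one F7.
- Chelation-controlled reduction of F7 with Zn(BH4)2 in Et2O at −78 → 0 °C delivers hydride past the hydrogen of the five-membered chelate. This corresponds to the erythro (αS,βR) alcohol.

Further compounds
F1 | step 10 | 1-(benzyloxy)-2-methoxy-4-[(2R)-2-methylbut-3-yn-1-yl]benzene | COc1cc(C[C@@H](C)C#C)ccc1OCc1ccccc1
F2 | step 10 | (4-bromo-2-methoxyphenoxy)triisopropylsilane | COc1cc(Br)ccc1O[Si](C(C)C)(C(C)C)C(C)C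
F3 | step 10 | {4-[(1E,3R)-4-(4-benzyloxy-3-methoxyphenyl)-2,3-dimethylbut-1-en-1-yl]-2-methoxyphenoxy}triisopropylsilane | COc1cc(C[C@@H](C)/C(C)=C/c2ccc(O[Si](C(C)C)(C(C)C)C(C)C)c(OC)c2)ccc1OCc1ccccc1
F4 | step 9 | 3-methoxy-4-(triisopropylsilyloxy)benzoic acid | COc1cc(C(=O)O)ccc1O[Si](C(C)C)(C(C)C)C(C)C
F5 | step 9 | N-{(2S,3R)-4-[4-(benzyloxy)-3-methoxyphenyl]-3-methylbutan-2-yl}-3-methoxy-4-(triisopropylsilyloxy)benzamide | COc1cc(C[C@@H](C)[C@H](C)NC(=O)c2ccc(O[Si](C(C)C)(C(C)C)C(C)C)c(OC)c2)ccc1OCc1ccccc1
F6 | step 9 | (3S,4R)-8-(benzyloxy)-7-methoxy-1-[3-methoxy-4-(triisopropylsilyloxy)phenyl]-3,4-dimethyl-4,5-dihydro-3H-2-benzazepine | CC(C)[Si](C(C)C)(C(C)C)Oc2ccc(C=3c4cc(OCc5ccccc5)c(OC)cc4C[C@@H](C)[C@H](C)N=3)cc2OC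
F7 | step 15 | (R)-1-[4-(benzyloxy)-3-methoxyphenyl]-2-{4-[(1S,2S,3R)-7-(benzyloxy)-6-methoxy-2,3-dimethyl-1,2,3,4-tetrahydronaphthalen-1-yl]-2-methoxyphenoxy}propan-1-one | COc1cc(C(=O)[C@@H](C)Oc2ccc([C@H]3c4cc(OCc5ccccc5)c(OC)cc4C[C@@H](C)[C@@H]3C)cc2OC)ccc1OCc1ccccc1
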